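As the chemist at the bench for Tuesday's and Friday's flasks, I wanted one number for each that I could reckon on paper.

| flask | free monomer | initiator | remark | time |
|---|---|---|---|---|
| zeta | 0.023 M (fed, over 15 h) | 3.9 mM | run made earlier; the fed solution adds 0.25 times the starting volume |  |
| eta | 0.055 M (fed, over 15 h) | 3.9 mM | run made earlier; the fed solution adds 0.25 times the starting volume |  |
| delta | 0.12 M (fed, over 15 h) | 3.9 mM | run made earlier; the fed solution adds 0.25 times the starting volume |  |
| epsilon | 0.10 M (fed, over 15 h) | 5.4 mM | run made earlier; the fed solution adds 0.25 times the starting volume |  |
| Tuesday's | 0.10 M (fed, over 15 h) | 3.9 mM | the fed solution adds 0.25 times the starting volume | 15 h |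
| Friday's | 0.030 M | 12 mM | everything together at the start, the whole solution of free monomer included, so that from the start the volume is larger by 0.25 times the starting volume | 15 h |

| run | time / h | monomer in chains / % |
|---|---|---|
| zeta | 1.33 | 1.0 |
| zeta | 3.00 | 0.5 |
| zeta | 6.00 | 2.0 |
| zeta | 15.0 | 21.6 |
| eta | 2.00 | 0 |
| eta | 5.00 | 0 |
| eta | 10.0 | 12.7 |
| eta | 15.0 | 34.0 |
| delta | 1.33 | 0 |
| delta | 3.00 | 2.0 |
| delta | 6.00 | 3.8 |
| delta | 15.0 | 45.6 |
| epsilon | 2.00 | 0.3 |
| epsilon | 5.00 | 3.9 |
| epsilon | 10.0 | 21.0 |
| epsilon | 15.0 | 50.8 |

(readings scatter by 1 percentage point)

* the winner by amount of monomer in chains, in percent of the free monomer charged; "neither" if no more than 2 percentage points parts them (Tuesday's / Friday's / neither)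
* how much monomer in chains is there at the end, in percent of the free monomer charged: Tuesday's
* how much monomer in chains is there at the end, in percent of the free monomer charged: Friday's

- amounts are per litre of the starting volume; all of the dose is in the solution fed
- the numbers in the tables scatter with a standard deviation of 1 percentage point
- percentages count the whole charge, also what has not yet gone in

I worked with exposure E, a time divided by the mean lifetime of free monomer, treating its loss as pseudo-first-order with a constant lifetime. I solved a fed flask at both ends. At small E the fraction in chains y is E/2, and at large E the fraction still free is 1/E. Joining the ends gives E = y/(1 − y) + y, so each reading at the end of dosing became an exposure.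

First the dose. By hand, a constant lifetime leaves E unchanged when the dose moves, but zeta read 0.492 and delta a higher 1.29, a reading of order 0.586 in the charge of free monomer. Scaled from delta by that order, Tuesday's exposure, its dosing time over the mean lifetime of its free monomer, came to 1.16, and the join turned this back into 42.5 %.

Next the initiator. By hand, more of it should raise E, and epsilon read 1.54, above my scaled figure for Tuesday's, a reading of order 0.864 in initiator.

Last the way of going in. By hand, free monomer present from the start has the whole time, so y = 1 − exp(−E). Carrying both orders to Friday's charges, and letting its larger volume pass unreckoned, I got an exposure of 1.52 and 78.0 %, more than my figure for Tuesday's.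

The forecast named Friday's, with 43 % for Tuesday's and 66 % for Friday's, holding that “the rate goes about as monomer^1.5”; my Friday's figure stood 12 percentage points above its own.

The flask gave 42.1 % for Tuesday's and 87.0 % for Friday's, and at 7.50 h Friday's held 0.00313 M of living end against 0.00139 M in Tuesday's.

    free monomer + initiator → living end + monomer in chains (k = 3.30 M⁻¹ h⁻¹)
    free monomer + living end → monomer in chains + living end, rate k2*[living end]*[free monomer] (k = 43.0 M⁻¹ h⁻¹)
    2 living end → dead end (k = 3.80 M⁻¹ h⁻¹)

Friday's left 13.0 % of its free monomer at the end, which reads back as an exposure of 2.04, larger than my 1.52. For the neighbour of Tuesday's charged with 0.060 M, the order 0.586 took 1.16 to 0.862, which the join turned into 34.2 %; the computed flask gave 35.5 %.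

The earlier runs and the new flask are simulated from invented constants, noise included.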